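**Retrosynthetic overview**
- The strategy rests on two features. C2 of ring C, the only stereocentre, holds ring B through a single C2–C1' bond beta to the C4 ketone. The C8 prenyl group of the fully substituted ring A lies para to O5, and both positions ortho to O5 (C6 with its OMe, and the ring-fusion carbon C4a) are blocked.
- Disconnection 1 (C2–C1'): the target comes from its diacetate, which comes from an enantioselective palladium-catalysed 1,4-addition of 4-acetoxyphenylboronic acid to 5-acetoxy-6,7-dimethoxy-8-prenylchromone.
- Disconnection 2 (C8–prenyl): a para-Claisen–Cope relay of a 5-O-prenyl ether (O5 to C6 to C8). The ether comes from peri-demethylation of 5,6,7-trimethoxychromone followed by O-prenylation.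
- Ring order: ring A is bought as 3,4,5-trimethoxyphenol; ring C is closed by Fries acetylation, enaminone formation and acid cyclisation; the prenyl group is relayed to C8; ring B is attached last.

Key step: step 8

Assumption: the target is the 2S enantiomer (priorities at C2: O1 > C1' > C3 > H). The (R)-antipode of the tert-butyl pyridine-oxazoline ligand is taken as the one that delivers 2S. This is to be confirmed on unsubstituted chromone with phenylboronic acid before the real substrate is committed; the (S)-ligand is used instead if the test shows the opposite sense.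

Step 1
Reactants: 1 3,4,5-trimethoxyphenol
Product: 3 2'-hydroxy-4',5',6'-trimethoxyacetophenone, via 3,4,5-trimethoxyphenyl acetate 2 (not isolated)
Conditions: Ac2O (1.5 equiv), BF3·OEt2 (3 equiv), 90 °C; then H2O
Reagents that add atoms: acetic anhydride, CC(=O)OC(C)=O
Why: BF3-promoted O-acetylation followed by Fries rearrangement should move the acetyl group to one of the two equivalent positions ortho to the phenol (the para position carries OMe), giving the hydrogen-bonded ortho-hydroxyacetophenone that supplies C4 and C3 of ring C.

Step 2
Reactants: 3 2'-hydroxy-4',5',6'-trimethoxyacetophenone; 4 N,N-dimethylformamide dimethyl acetal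
Product: 5 (E)-3-(dimethylamino)-1-(2-hydroxy-4,5,6-trimethoxyphenyl)prop-2-en-1-one
Conditions: 4 (2 equiv), toluene, 100 °C
Reagents that add atoms: none
Why: Condensation of the acidic methyl ketone with the amide acetal (enaminone formation) should give the E-enaminone with loss of two molecules of methanol, adding the future C2 while the chelated phenol stays free.

Step 3
Reactants: 5 (E)-3-(dimethylamino)-1-(2-hydroxy-4,5,6-trimethoxyphenyl)prop-2-en-1-one
Product: 6 5,6,7-trimethoxychromone
Conditions: conc. HCl, CH2Cl2, 40 °C
Reagents that add atoms: none
Why: Acid promotes 6-endo conjugate addition of the phenol oxygen to the protonated enaminone and elimination of dimethylamine (enaminone-to-chromone cyclisation), which closes ring C as the 4-pyranone.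

Step 4
Reactants: 6 5,6,7-trimethoxychromone
Product: 7 5-hydroxy-6,7-dimethoxychromone
Conditions: BCl3 (1.5 equiv), CH2Cl2, −78 to 0 °C; then H2O
Reagents that add atoms: none
Why: In this chelation-directed Lewis-acid ether cleavage, boron held between the C4 carbonyl and the peri O5 activates only the 5-OMe towards chloride attack at methyl, so a limited amount of BCl3 at low temperature should spare the 6- and 7-OMe groups.

Step 5
Reactants: 7 5-hydroxy-6,7-dimethoxychromone; 8 prenyl bromide (1-bromo-3-methylbut-2-ene)
Product: 9 6,7-dimethoxy-5-(3-methylbut-2-enyloxy)chromone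
Conditions: 8 (1.5 equiv), K2CO3, DMF, 50 °C
Reagents that add atoms: none
Why: In this Williamson etherification the phenoxide of 7 displaces bromide from the primary allylic halide in a polar aprotic solvent that favours O- over C-alkylation, and 7 has no other acidic site.

Step 6
Reactants: 9 6,7-dimethoxy-5-(3-methylbut-2-enyloxy)chromone
Product: 12 5-hydroxy-6,7-dimethoxy-8-(3-methylbut-2-enyl)chromone, via C6 ortho-dienone 10 (not isolated), via C8 para-dienone 11 (not isolated)
Conditions: Eu(fod)3 [europium tris(6,6,7,7,8,8,8-heptafluoro-2,2-dimethyloctane-3,5-dionate)] (10 mol %), CHCl3, 60 °C, sealed tube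
Reagents that add atoms: none
Why: In this para-Claisen (Claisen–Cope) rearrangement the trivalent europium Lewis acid chelated between the C4 carbonyl and O5 accelerates the [3,3] shift from O5 to C6, where the methoxy group prevents re-aromatisation, so a second [3,3] (Cope) shift carries the allyl unit to C8 with normal prenyl connectivity and tautomerisation of the C8-H dienone restores ring A with a free 5-OH; C4a, the other ortho position, is a ring-fusion carbon and cannot compete.

Step 7
Reactants: 12 5-hydroxy-6,7-dimethoxy-8-(3-methylbut-2-enyl)chromone
Product: 13 5-acetoxy-6,7-dimethoxy-8-(3-methylbut-2-enyl)chromone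
Conditions: Ac2O, pyridine, DMAP (cat.), CH2Cl2, rt
Reagents that add atoms: acetic anhydride, CC(=O)OC(C)=O
Why: DMAP-catalysed acylation overcomes the low nucleophilicity of the hydrogen-bonded peri phenol, and the acetate removes the O4/O5 chelating site and makes the enone more electron-poor for the next step.

Step 8
Reactants: 13 5-acetoxy-6,7-dimethoxy-8-(3-methylbut-2-enyl)chromone; 14 4-acetoxyphenylboronic acid
Product: 15 (2S)-5-acetoxy-2-(4-acetoxyphenyl)-6,7-dimethoxy-8-(3-methylbut-2-enyl)chroman-4-one
Conditions: 14 (2 equiv), Pd(OCOCF3)2 (10 mol %), (R)-t-BuPyOx [(R)-4-tert-butyl-2-(pyridin-2-yl)-4,5-dihydrooxazole] (12 mol %), NH4PF6 (30 mol %), H2O (5 equiv), ClCH2CH2Cl, 60 °C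
Reagents that add atoms: none
Why: The aryl group of 14 transmetalates to the cationic divalent palladium centre held by the pyridine-oxazoline ligand, the C2=C3 bond of 13 binds and inserts with aryl delivered to C2 and palladium to C3 (a palladium enolate), and protonolysis by water releases 15 and returns divalent palladium without any change of oxidation state. The closest known reaction type is the palladium/pyridine-oxazoline-catalysed asymmetric conjugate addition of arylboronic acids to cyclic enones and 2-unsubstituted chromones. No ring is closed: ring C is already present and is only converted from chromone to chroman-4-one as the C2–C1' bond to ring B forms. The new C2 stereocentre is controlled by the ligand, whose tert-butyl group shields one enantioface of the planar enone so that the aryl group should arrive on the face that gives 2S. The step needs enantioface selectivity and chemoselectivity for the enone over the prenyl alkene; the first comes from the ligand, the second from the polarised chromone enone, which the 5-acetate makes more electrophilic and frees of its chelating site, so that it inserts far more readily than the unactivated trisubstituted alkene. No phenol sits ortho to the prenyl group (O1 is part of ring C, O7 is a methyl ether), so an oxidative Wacker-type cyclisation onto the alkene is not available.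

Step 9
Reactants: 15 (2S)-5-acetoxy-2-(4-acetoxyphenyl)-6,7-dimethoxy-8-(3-methylbut-2-enyl)chroman-4-one
Product: 16 (2S)-5-hydroxy-2-(4-hydroxyphenyl)-6,7-dimethoxy-8-(3-methylbut-2-enyl)chroman-4-one
Conditions: NH4OAc (10 equiv), MeOH/H2O (4:1), rt
Reagents that add atoms: none
Why: Aryl acetates are cleaved by mild acetate-buffered solvolysis because phenoxides are good leaving groups, and since no strong base is present the retro-oxa-Michael opening of ring C that would racemise C2 is avoided, so the 2S configuration should be retained.

**Compound list**
1 | 3,4,5-trimethoxyphenol | COc1cc(O)cc(OC)c1OC | starting material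
2 | 3,4,5-trimethoxyphenyl acetate | CC(=O)Oc1cc(OC)c(OC)c(OC)c1 | intermediate
3 | 2'-hydroxy-4',5',6'-trimethoxyacetophenone | CC(=O)c1c(O)cc(OC)c(OC)c1OC | intermediate
4 | N,N-dimethylformamide dimethyl acetal | COC(OC)N(C)C | starting material
5 | (E)-3-(dimethylamino)-1-(2-hydroxy-4,5,6-trimethoxyphenyl)prop-2-en-1-one | CN(C)/C=C/C(=O)c1c(O)cc(OC)c(OC)c1OC | intermediate
6 | 5,6,7-trimethoxychromone | COc1cc2occc(=O)c2c(OC)c1OC | intermediate
7 | 5-hydroxy-6,7-dimethoxychromone | COc1cc2occc(=O)c2c(O)c1OC | intermediate
8 | prenyl bromide (1-bromo-3-methylbut-2-ene) | CC(C)=CCBr | starting material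
9 | 6,7-dimethoxy-5-(3-methylbut-2-enyloxy)chromone | COc1cc2occc(=O)c2c(OCC=C(C)C)c1OC | intermediate
10 | C6 ortho-dienone: 6,7-dimethoxy-6-(2-methylbut-3-en-2-yl)chromene-4,5(6H)-dione | COC1=CC2=C(C(=O)C=CO2)C(=O)C1(OC)C(C)(C)C=C | intermediate
11 | C8 para-dienone: 6,7-dimethoxy-8-(3-methylbut-2-enyl)chromene-4,5(8H)-dione | COC1=C(OC)C(CC=C(C)C)C2=C(C(=O)C=CO2)C1=O | intermediate
12 | 5-hydroxy-6,7-dimethoxy-8-(3-methylbut-2-enyl)chromone | COc1c(O)c2c(=O)ccoc2c(CC=C(C)C)c1OC | intermediate
13 | 5-acetoxy-6,7-dimethoxy-8-(3-methylbut-2-enyl)chromone | COc1c(OC(C)=O)c2c(=O)ccoc2c(CC=C(C)C)c1OC | intermediate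
14 | 4-acetoxyphenylboronic acid | CC(=O)Oc1ccc(B(O)O)cc1 | starting material
15 | (2S)-5-acetoxy-2-(4-acetoxyphenyl)-6,7-dimethoxy-8-(3-methylbut-2-enyl)chroman-4-one | COc1c(OC(C)=O)c2c(c(CC=C(C)C)c1OC)O[C@H](c1ccc(OC(C)=O)cc1)CC2=O | intermediate
16 | (2S)-5-hydroxy-2-(4-hydroxyphenyl)-6,7-dimethoxy-8-(3-methylbut-2-enyl)chroman-4-one | COc1c(O)c2c(c(CC=C(C)C)c1OC)O[C@H](c1ccc(O)cc1)CC2=O | target

**Step count**
Total steps: 9. Longest linear sequence: 9 steps (1 to 16); compounds 4, 8 and 14 are bought and enter directly.

**Steps most likely to fail, with fallbacks**

Step 8. Insertion into the electron-rich, peri-substituted chromone may be slow, so that protodeboronation and homocoupling of the boronic acid win. The 5-acetate may be lost during the reaction, which restores a chelating phenol. Enantioface discrimination may be insufficient. The fallback changes the metal, the ligand class and the protecting-group logic, and sets out from 12. The peri phenol of 12 is converted with chloromethyl methyl ether and NaH in DMF at 0 °C into 5-(methoxymethoxy)-6,7-dimethoxy-8-(3-methylbut-2-enyl)chromone F1. A 1,4-addition catalysed by monovalent rhodium ([RhCl(C2H4)2]2, a chiral 2,5-diphenylbicyclo[2.2.2]octa-2,5-diene ligand of the antipode that gives 2S, substoichiometric aqueous KOH, dioxane, 50 °C) then transfers the aryl group of bought 4-(methoxymethoxy)phenylboronic acid F2 to C2. This should give (2S)-6,7-dimethoxy-5-(methoxymethoxy)-2-[4-(methoxymethoxy)phenyl]-8-(3-methylbut-2-enyl)chroman-4-one F3. Both acetals are base-stable during the addition and are then removed by acidic methanolysis (HCl, MeOH, 40 °C), conditions that do not trigger the base-induced opening of ring C. The fallback comes back to the route at 16 and replaces steps 7 to 9.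

Step 6. Ionisation of the allylic ether (loss of the prenyl group, returning 7) may outrun the two sigmatropic shifts, or the relay may stall or divert at the blocked dienone stage. The fallback installs the C8–prenyl bond by cross-coupling and sets out from 7. Electrophilic iodination at C8, the only free position of ring A and para to the 5-OH (N-iodosuccinimide, cat. CF3CO2H, MeCN, 0 °C), should give 5-hydroxy-8-iodo-6,7-dimethoxychromone F4. Suzuki–Miyaura coupling of F4 with bought 3-methylbut-2-enylboronic acid pinacol ester F5 follows (Pd(OAc)2 with a bulky biarylphosphine chosen for alpha-selective, linear allyl transfer, K3PO4, THF/H2O, 60 °C). It should place the normal prenyl group on C8 and comes back to the route at 12, replacing steps 5 and 6.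

Step 5. O-alkylation of the hydrogen-bonded, doubly flanked peri phenol may be sluggish, with competing decomposition of the allylic bromide and C-alkylation. The fallback sets out from 7 and uses a Mitsunobu etherification in place of the base-mediated displacement: 7 is treated with bought 3-methylbut-2-en-1-ol F6, PPh3 and diisopropyl azodicarboxylate in THF at 0 °C to rt. The phenol acts as the acidic partner and no phenoxide has to be formed. The fallback comes back to the route at 9.

**Further compounds**
F1 | step 8 | 5-(methoxymethoxy)-6,7-dimethoxy-8-(3-methylbut-2-enyl)chromone | COCOc1c(OC)c(OC)c(CC=C(C)C)c2occc(=O)c12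
F2 | step 8 | 4-(methoxymethoxy)phenylboronic acid (bought) | COCOc1ccc(B(O)O)cc1
F3 | step 8 | (2S)-6,7-dimethoxy-5-(methoxymethoxy)-2-[4-(methoxymethoxy)phenyl]-8-(3-methylbut-2-enyl)chroman-4-one | COc1c(OCOC)c2c(c(CC=C(C)C)c1OC)O[C@H](c1ccc(OCOC)cc1)CC2=O
F4 | step 6 | 5-hydroxy-8-iodo-6,7-dimethoxychromone | COc1c(O)c2c(=O)ccoc2c(I)c1OC
F5 | step 6 | 3-methylbut-2-enylboronic acid pinacol ester (bought) | CC(C)=CCB1OC(C)(C)C(C)(C)O1
F6 | step 5 | 3-methylbut-2-en-1-ol (bought) | CC(C)=CCO
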